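**Retrosynthetic overview**

- The aryl ether is made last by Mitsunobu coupling with purchased umbelliferone, and the propanoic acid chain is cut back by two carbons to a carboxyl on the quaternary ring carbon.
- Feature: numbering the carbocycle C1 (CH–isopropenyl), C2=C3(CH3), C4 (CH–CH2OAr), C5 (quaternary) and C6 (CH2), the unit C2=C3–C4–C5–CO2H is a γ,δ-unsaturated acid, and C6–C1 can tie that carboxyl to an oxygen on C2 as a 6-alkenyl δ-lactone.
- Key disconnection: Ireland–Claisen ring contraction of the lactone silyl ketene acetal, forming C4–C5 and breaking the C2–O bond.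
- The lactone comes from ring-closing metathesis of a methacrylate whose two stereocentres are set by a phosphoric acid-catalysed anti-pentadienylboration of a prenol-derived enal.
- Ring order: dihydropyranone first (metathesis), cyclohexene second (by contraction of that lactone), coumarin bought intact and attached last.

Key step: step 9

Remark on the chemistry (assumption): by analogy with simple aldehydes, (S)-TRIP is taken to direct allyl transfer to the Si face of the enal; should the first run give the enantiomeric alcohol, (R)-TRIP is used and nothing else changes.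

**Route**

Step 1
Reactants: 1 2-methylbut-1-en-3-yne
Product: 2 (E)-4,4,5,5-tetramethyl-2-(3-methylbuta-1,3-dien-1-yl)-1,3,2-dioxaborolane
Conditions: HBpin, Cp2ZrHCl (5 mol %), Et3N (10 mol %), neat, sealed tube, 60 °C
Reagents that add atoms: pinacolborane, [H]B1OC(C)(C)C(C)(C)O1
Why: Zirconocene hydride-catalysed hydroboration adds H–B syn across the terminal alkyne with boron on the terminal carbon, which should give the (E)-dienylboronate and leave the 1,1-disubstituted alkene untouched.

Step 2
Reactants: 2 (E)-4,4,5,5-tetramethyl-2-(3-methylbuta-1,3-dien-1-yl)-1,3,2-dioxaborolane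
Product: 4 (E)-4,4,5,5-tetramethyl-2-(4-methylpenta-2,4-dien-1-yl)-1,3,2-dioxaborolane, via lithium chloromethylboronate complex 3 (not isolated)
Conditions: ICH2Cl, n-BuLi, THF, −78 °C to rt
Reagents that add atoms: chloroiodomethane, ClCI
Why: Matteson homologation, in which chloromethyllithium formed in situ adds to boron and 1,2-migration of the dienyl group with loss of chloride inserts one CH2, the (E)-alkene being carried over unchanged.

Step 3
Reactants: 5 prenol (3-methylbut-2-en-1-ol)
Product: 6 tert-butyldimethyl[(3-methylbut-2-en-1-yl)oxy]silane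
Conditions: TBSCl, imidazole, DMF, 0 °C to rt
Reagents that add atoms: tert-butyldimethylsilyl chloride, CC(C)(C)[Si](C)(C)Cl
Why: Imidazole-mediated silylation of the primary allylic alcohol is routine and masks the oxygen that later becomes the aryl ether oxygen.

Step 4
Reactants: 6 tert-butyldimethyl[(3-methylbut-2-en-1-yl)oxy]silane
Product: 7 (E)-4-[(tert-butyldimethylsilyl)oxy]-2-methylbut-2-en-1-ol
Conditions: SeO2 (0.1 equiv), t-BuOOH, salicylic acid (cat.), CH2Cl2, rt
Reagents that add atoms: selenium dioxide, O=[Se]=O (transfers the oxygen); tert-butyl hydroperoxide, CC(C)(C)OO (terminal oxidant that restores it)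
Why: Allylic oxidation with SeO2 (Riley oxidation, ene reaction then [2,3]-sigmatropic shift) attacks the methyl group trans to the CH2OTBS chain and so should give the (E)-allylic alcohol, any over-oxidised aldehyde being the product of step 5 and carried along.

Step 5
Reactants: 7 (E)-4-[(tert-butyldimethylsilyl)oxy]-2-methylbut-2-en-1-ol
Product: 8 (E)-4-[(tert-butyldimethylsilyl)oxy]-2-methylbut-2-enal
Conditions: MnO2, CH2Cl2, rt
Reagents that add atoms: none
Why: Activated MnO2 oxidises allylic alcohols selectively to enals without touching the silyl ether or isomerising the (E)-alkene.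

Step 6
Reactants: 4 (E)-4,4,5,5-tetramethyl-2-(4-methylpenta-2,4-dien-1-yl)-1,3,2-dioxaborolane; 8 (E)-4-[(tert-butyldimethylsilyl)oxy]-2-methylbut-2-enal
Product: 10 (2E,4S,5R)-1-[(tert-butyldimethylsilyl)oxy]-3-methyl-5-(prop-1-en-2-yl)hepta-2,6-dien-4-ol, via borate ester 9 (not isolated)
Conditions: (S)-TRIP [(S)-3,3'-bis(2,4,6-triisopropylphenyl)-1,1'-binaphthyl-2,2'-diyl hydrogen phosphate] (5 mol %), 4 Å MS, PhMe, −30 °C; aq. NaHCO3 work-up
Reagents that add atoms: none
Why: Chiral phosphoric acid-catalysed allylboration, in which the (E)-boronate reacts at its γ-carbon through a closed chair with isopropenyl and the enal residue both equatorial (setting the anti relation of C4–OH and C5), while the (S)-catalyst hydrogen-bonded to a boronate oxygen should expose the Si face of the aldehyde and so set (4S).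

Step 7
Reactants: 10 (2E,4S,5R)-1-[(tert-butyldimethylsilyl)oxy]-3-methyl-5-(prop-1-en-2-yl)hepta-2,6-dien-4-ol; 11 methacryloyl chloride
Product: 12 (2E,4S,5R)-1-[(tert-butyldimethylsilyl)oxy]-3-methyl-5-(prop-1-en-2-yl)hepta-2,6-dien-4-yl 2-methylprop-2-enoate
Conditions: Et3N, DMAP (cat.), CH2Cl2, 0 °C to rt
Reagents that add atoms: none
Why: DMAP-catalysed acylation of the secondary alcohol under amine base avoids any metal alkoxide, so the 3-hydroxy-1,5-diene cannot undergo anionic oxy-Cope rearrangement and both stereocentres are kept.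

Step 8
Reactants: 12 (2E,4S,5R)-1-[(tert-butyldimethylsilyl)oxy]-3-methyl-5-(prop-1-en-2-yl)hepta-2,6-dien-4-yl 2-methylprop-2-enoate
Product: 13 (5R,6S)-6-[(2E)-4-[(tert-butyldimethylsilyl)oxy]but-2-en-2-yl]-3-methyl-5-(prop-1-en-2-yl)-5,6-dihydro-2H-pyran-2-one
Conditions: second-generation Grubbs catalyst (H2IMes)(PCy3)Cl2Ru=CHPh (5 mol %), 1,4-benzoquinone (10 mol %), PhMe (5 mM), 80 °C
Reagents that add atoms: none
Why: Ring-closing metathesis, in which the ruthenium carbene forms at the monosubstituted vinyl group and can close only onto the methacrylate alkene (the isopropenyl and trisubstituted alkenes would give three- or four-membered rings), so the anti alcohol should become the trans-5,6-disubstituted α-methyl unsaturated δ-lactone.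

Step 9
Reactants: 13 (5R,6S)-6-[(2E)-4-[(tert-butyldimethylsilyl)oxy]but-2-en-2-yl]-3-methyl-5-(prop-1-en-2-yl)-5,6-dihydro-2H-pyran-2-one
Product: 17 (1R,2S,5S)-2-{[(tert-butyldimethylsilyl)oxy]methyl}-1,3-dimethyl-5-(prop-1-en-2-yl)cyclohex-3-ene-1-carboxylic acid, via lithium enolate 14 (not isolated), via silyl ketene acetal 15 (not isolated), via trimethylsilyl ester 16 (not isolated)
Conditions: LiBH(s-Bu)3 (L-Selectride), THF, −78 °C; TMSCl, Et3N, −78 °C to rt; PhMe, 100 °C; aq. citric acid, THF, rt
Reagents that add atoms: chlorotrimethylsilane, C[Si](C)(C)Cl (its Me3Si group is carried only by intermediates 15 and 16 and is lost on hydrolysis)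
Why: Hydride from LiBH(s-Bu)3 adds to C4 of the unsaturated lactone, TMSCl silylates enolate 14 on oxygen to the ring-locked ketene acetal 15, and on heating the O1–C6 bond breaks as C3 of the ketene acetal bonds to the CH(CH2OTBS) terminus of the side-chain alkene in a concerted [3,3] shift (Ireland–Claisen rearrangement), after which water cleaves silyl ester 16. The closest known reactions are the thermal ring contraction of 6-alkenyl δ-lactone silyl ketene acetals to cyclohex-3-enecarboxylic acids and the reductive Ireland–Claisen rearrangement of allyl enoates, in which a conjugate hydride addition supplies the ketene acetal. The cyclohexene is closed by ring contraction of the lactone: the two-carbon bridge C4–C5 between the reacting termini allows only a boat, bicyclo[2.2.2]-like transition state with the alkenyl group axial, and C3, C4, C5, C6 and the two alkene carbons become the carbocycle. The C6–O chirality is transferred suprafacially to the new CH(CH2OTBS) and quaternary centres: the (E)-alkene holds CH2OTBS in the outer position of the boat and hence cis to the new carboxyl, and the trans arrangement in the lactone keeps the isopropenyl group on the side away from the allyl unit, so that it ends on the same face as both, its own carbon not taking part. The step needs complete facial transfer and O- rather than C-silylation; the enforced boat, the fixed ketene acetal geometry and the defined (E)-alkene should secure the first and the fully substituted enolate carbon the second, while formation of the silyl ester carbonyl drives the creation of the quaternary centre.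

Step 10
Reactants: 17 (1R,2S,5S)-2-{[(tert-butyldimethylsilyl)oxy]methyl}-1,3-dimethyl-5-(prop-1-en-2-yl)cyclohex-3-ene-1-carboxylic acid
Product: 18 [(1R,2S,5S)-2-{[(tert-butyldimethylsilyl)oxy]methyl}-1,3-dimethyl-5-(prop-1-en-2-yl)cyclohex-3-en-1-yl]methanol
Conditions: LiAlH4, THF, 0 °C to rt; H2O, aq. NaOH work-up
Reagents that add atoms: none
Why: LiAlH4 reduces the hindered carboxylic acid to the primary neopentyl alcohol, while the isolated alkenes and the primary TBS ether should survive at or below room temperature and no stereocentre is involved.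

Step 11
Reactants: 18 [(1R,2S,5S)-2-{[(tert-butyldimethylsilyl)oxy]methyl}-1,3-dimethyl-5-(prop-1-en-2-yl)cyclohex-3-en-1-yl]methanol
Product: 19 (1R,2S,5S)-2-{[(tert-butyldimethylsilyl)oxy]methyl}-1,3-dimethyl-5-(prop-1-en-2-yl)cyclohex-3-ene-1-carbaldehyde
Conditions: Pr4N[RuO4] (TPAP, 5 mol %), NMO, 4 Å MS, CH2Cl2, rt
Reagents that add atoms: none
Why: Ley–Griffith oxidation (catalytic perruthenate with NMO) stops at the aldehyde, which has no α-hydrogen and therefore cannot epimerise.

Step 12
Reactants: 19 (1R,2S,5S)-2-{[(tert-butyldimethylsilyl)oxy]methyl}-1,3-dimethyl-5-(prop-1-en-2-yl)cyclohex-3-ene-1-carbaldehyde; 20 trimethyl phosphonoacetate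
Product: 21 methyl (2E)-3-[(1S,2S,5S)-2-{[(tert-butyldimethylsilyl)oxy]methyl}-1,3-dimethyl-5-(prop-1-en-2-yl)cyclohex-3-en-1-yl]prop-2-enoate
Conditions: NaH, THF, 0 °C to 40 °C
Reagents that add atoms: none
Why: Horner–Wadsworth–Emmons olefination of the non-enolisable aldehyde with the stabilised phosphonate anion should give the (E)-enoate and adds the two carbons that complete the propanoate chain.

Step 13
Reactants: 21 methyl (2E)-3-[(1S,2S,5S)-2-{[(tert-butyldimethylsilyl)oxy]methyl}-1,3-dimethyl-5-(prop-1-en-2-yl)cyclohex-3-en-1-yl]prop-2-enoate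
Product: 22 methyl 3-[(1R,2R,5S)-2-{[(tert-butyldimethylsilyl)oxy]methyl}-1,3-dimethyl-5-(prop-1-en-2-yl)cyclohex-3-en-1-yl]propanoate
Conditions: [(Ph3P)CuH]6 (5 mol %), Me(EtO)2SiH, t-BuOH, PhMe, rt
Reagents that add atoms: none
Why: Copper hydride adds hydride 1,4 only to the electron-poor conjugated alkene, t-BuOH protonates the copper enolate and the silane regenerates the hydride, so the isopropenyl and ring alkenes and the ester should remain untouched.

Step 14
Reactants: 22 methyl 3-[(1R,2R,5S)-2-{[(tert-butyldimethylsilyl)oxy]methyl}-1,3-dimethyl-5-(prop-1-en-2-yl)cyclohex-3-en-1-yl]propanoate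
Product: 23 methyl 3-[(1R,2R,5S)-2-(hydroxymethyl)-1,3-dimethyl-5-(prop-1-en-2-yl)cyclohex-3-en-1-yl]propanoate
Conditions: TBAF, AcOH, THF, rt
Reagents that add atoms: none
Why: Fluoride cleaves the Si–O bond of the primary silyl ether, and buffering with AcOH keeps the liberated alkoxide from attacking the methyl ester.

Step 15
Reactants: 23 methyl 3-[(1R,2R,5S)-2-(hydroxymethyl)-1,3-dimethyl-5-(prop-1-en-2-yl)cyclohex-3-en-1-yl]propanoate; 24 umbelliferone (7-hydroxycoumarin)
Product: 25 methyl 3-[(1R,2R,5S)-1,3-dimethyl-2-{[(2-oxo-2H-chromen-7-yl)oxy]methyl}-5-(prop-1-en-2-yl)cyclohex-3-en-1-yl]propanoate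
Conditions: PPh3, DIAD, THF, 0 °C to 40 °C
Reagents that add atoms: none
Why: Mitsunobu etherification, in which the phenol (pKa about 8) protonates the betaine and its phenoxide displaces the oxyphosphonium group at the primary carbon, which is not a stereocentre, so the three ring centres are unaffected.

Step 16
Reactants: 25 methyl 3-[(1R,2R,5S)-1,3-dimethyl-2-{[(2-oxo-2H-chromen-7-yl)oxy]methyl}-5-(prop-1-en-2-yl)cyclohex-3-en-1-yl]propanoate
Product: 28 3-[(1R,2R,5S)-1,3-dimethyl-2-{[(2-oxo-2H-chromen-7-yl)oxy]methyl}-5-(prop-1-en-2-yl)cyclohex-3-en-1-yl]propanoic acid (target CNP0301632.1), via lithium carboxylate 26 (not isolated), via ring-opened coumarinate salt 27 (not isolated)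
Conditions: LiOH, THF/MeOH/H2O, rt; then 1 M HCl to pH 2, rt
Reagents that add atoms: lithium hydroxide, [Li+].[OH-] (its oxygen ends up in the carboxyl group)
Why: Saponification of the unhindered methyl ester by hydroxide (acyl–oxygen cleavage), in which hydroxide also opens the coumarin lactone reversibly to the (Z)-2-hydroxycinnamate that keeps its cis geometry at room temperature and should relactonise on acidification, no stereocentre being touched.

**Compound list**

1 | 2-methylbut-1-en-3-yne | C=C(C)C#C | starting material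
2 | (E)-4,4,5,5-tetramethyl-2-(3-methylbuta-1,3-dien-1-yl)-1,3,2-dioxaborolane | C=C(C)/C=C/B1OC(C)(C)C(C)(C)O1 | intermediate
3 | lithium (E)-chloromethyl(3-methylbuta-1,3-dien-1-yl)(pinacolato)borate | C=C(C)/C=C/[B-]1(CCl)OC(C)(C)C(C)(C)O1.[Li+] | intermediate (not isolated)
4 | (E)-4,4,5,5-tetramethyl-2-(4-methylpenta-2,4-dien-1-yl)-1,3,2-dioxaborolane | C=C(C)/C=C/CB1OC(C)(C)C(C)(C)O1 | intermediate
5 | prenol (3-methylbut-2-en-1-ol) | CC(C)=CCO | starting material
6 | tert-butyldimethyl[(3-methylbut-2-en-1-yl)oxy]silane | CC(C)=CCO[Si](C)(C)C(C)(C)C | intermediate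
7 | (E)-4-[(tert-butyldimethylsilyl)oxy]-2-methylbut-2-en-1-ol | OC/C(C)=C/CO[Si](C)(C)C(C)(C)C | intermediate
8 | (E)-4-[(tert-butyldimethylsilyl)oxy]-2-methylbut-2-enal | O=C/C(C)=C/CO[Si](C)(C)C(C)(C)C | intermediate
9 | pinacol borate ester of alcohol 10 (O–Bpin at C4) | C=C[C@H](C(C)=C)[C@H](OB1OC(C)(C)C(C)(C)O1)/C(C)=C/CO[Si](C)(C)C(C)(C)C | intermediate (not isolated)
10 | (2E,4S,5R)-1-[(tert-butyldimethylsilyl)oxy]-3-methyl-5-(prop-1-en-2-yl)hepta-2,6-dien-4-ol (anti) | C=C[C@H](C(C)=C)[C@H](O)/C(C)=C/CO[Si](C)(C)C(C)(C)C | intermediate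
11 | methacryloyl chloride | C=C(C)C(Cl)=O | starting material
12 | (2E,4S,5R)-1-[(tert-butyldimethylsilyl)oxy]-3-methyl-5-(prop-1-en-2-yl)hepta-2,6-dien-4-yl 2-methylprop-2-enoate | C=C[C@H](C(C)=C)[C@H](OC(=O)C(C)=C)/C(C)=C/CO[Si](C)(C)C(C)(C)C | intermediate
13 | (5R,6S)-6-[(2E)-4-[(tert-butyldimethylsilyl)oxy]but-2-en-2-yl]-3-methyl-5-(prop-1-en-2-yl)-5,6-dihydro-2H-pyran-2-one (trans) | CC1=C[C@H](C(C)=C)[C@@H](/C(C)=C/CO[Si](C)(C)C(C)(C)C)OC1=O | intermediate
14 | lithium enolate of the saturated lactone (lithium (2S,3R)-2-alkenyl-5-methyl-3-(prop-1-en-2-yl)-3,4-dihydro-2H-pyran-6-olate) | CC1=C([O-])O[C@H](/C(C)=C/CO[Si](C)(C)C(C)(C)C)[C@@H](C(C)=C)C1.[Li+] | intermediate (not isolated)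
15 | (2S,3R)-2-[(2E)-4-[(tert-butyldimethylsilyl)oxy]but-2-en-2-yl]-5-methyl-3-(prop-1-en-2-yl)-6-[(trimethylsilyl)oxy]-3,4-dihydro-2H-pyran | CC1=C(O[Si](C)(C)C)O[C@H](/C(C)=C/CO[Si](C)(C)C(C)(C)C)[C@@H](C(C)=C)C1 | intermediate (not isolated)
16 | trimethylsilyl (1R,2S,5S)-2-{[(tert-butyldimethylsilyl)oxy]methyl}-1,3-dimethyl-5-(prop-1-en-2-yl)cyclohex-3-ene-1-carboxylate | C=C(C)[C@@H]1C=C(C)[C@H](CO[Si](C)(C)C(C)(C)C)[C@](C)(C(=O)O[Si](C)(C)C)C1 | intermediate (not isolated)
17 | (1R,2S,5S)-2-{[(tert-butyldimethylsilyl)oxy]methyl}-1,3-dimethyl-5-(prop-1-en-2-yl)cyclohex-3-ene-1-carboxylic acid | C=C(C)[C@@H]1C=C(C)[C@H](CO[Si](C)(C)C(C)(C)C)[C@](C)(C(=O)O)C1 | intermediate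
18 | [(1R,2S,5S)-2-{[(tert-butyldimethylsilyl)oxy]methyl}-1,3-dimethyl-5-(prop-1-en-2-yl)cyclohex-3-en-1-yl]methanol | C=C(C)[C@@H]1C=C(C)[C@H](CO[Si](C)(C)C(C)(C)C)[C@](C)(CO)C1 | intermediate
19 | (1R,2S,5S)-2-{[(tert-butyldimethylsilyl)oxy]methyl}-1,3-dimethyl-5-(prop-1-en-2-yl)cyclohex-3-ene-1-carbaldehyde | C=C(C)[C@@H]1C=C(C)[C@H](CO[Si](C)(C)C(C)(C)C)[C@](C)(C=O)C1 | intermediate
20 | trimethyl phosphonoacetate | COC(=O)CP(=O)(OC)OC | starting material
21 | methyl (2E)-3-[(1S,2S,5S)-2-{[(tert-butyldimethylsilyl)oxy]methyl}-1,3-dimethyl-5-(prop-1-en-2-yl)cyclohex-3-en-1-yl]prop-2-enoate | C=C(C)[C@@H]1C=C(C)[C@H](CO[Si](C)(C)C(C)(C)C)[C@](C)(/C=C/C(=O)OC)C1 | intermediate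
22 | methyl 3-[(1R,2R,5S)-2-{[(tert-butyldimethylsilyl)oxy]methyl}-1,3-dimethyl-5-(prop-1-en-2-yl)cyclohex-3-en-1-yl]propanoate | C=C(C)[C@@H]1C=C(C)[C@H](CO[Si](C)(C)C(C)(C)C)[C@](C)(CCC(=O)OC)C1 | intermediate
23 | methyl 3-[(1R,2R,5S)-2-(hydroxymethyl)-1,3-dimethyl-5-(prop-1-en-2-yl)cyclohex-3-en-1-yl]propanoate | C=C(C)[C@@H]1C=C(C)[C@H](CO)[C@](C)(CCC(=O)OC)C1 | intermediate
24 | umbelliferone (7-hydroxycoumarin) | O=c1ccc2ccc(O)cc2o1 | starting material
25 | methyl 3-[(1R,2R,5S)-1,3-dimethyl-2-{[(2-oxo-2H-chromen-7-yl)oxy]methyl}-5-(prop-1-en-2-yl)cyclohex-3-en-1-yl]propanoate | C=C(C)[C@@H]1C=C(C)[C@H](COc2ccc3ccc(=O)oc3c2)[C@](C)(CCC(=O)OC)C1 | intermediate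
26 | lithium 3-[(1R,2R,5S)-1,3-dimethyl-2-{[(2-oxo-2H-chromen-7-yl)oxy]methyl}-5-(prop-1-en-2-yl)cyclohex-3-en-1-yl]propanoate | C=C(C)[C@@H]1C=C(C)[C@H](COc2ccc3ccc(=O)oc3c2)[C@](C)(CCC(=O)[O-])C1.[Li+] | intermediate (not isolated)
27 | trilithium salt of ring-opened 26: (Z)-3-(2-oxido-4-alkoxyphenyl)prop-2-enoate with the propanoate as carboxylate | C=C(C)[C@@H]1C=C(C)[C@H](COc2ccc(/C=C\C(=O)[O-])c([O-])c2)[C@](C)(CCC(=O)[O-])C1.[Li+].[Li+].[Li+] | intermediate (not isolated)
28 | 3-[(1R,2R,5S)-1,3-dimethyl-2-{[(2-oxo-2H-chromen-7-yl)oxy]methyl}-5-(prop-1-en-2-yl)cyclohex-3-en-1-yl]propanoic acid (CNP0301632.1) | C=C(C)[C@@H]1C=C(C)[C@H](COc2ccc3ccc(=O)oc3c2)[C@](C)(CCC(=O)O)C1 | target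

**Step count and risks**

Total step count: 16. Longest linear sequence: 14 steps (prenol 5 to target 28, steps 3 to 16).

The three steps most likely to fail:

Step 9. Competing 1,2-reduction of the lactone carbonyl, Michael addition of enolate 14 to unreacted 13, or C-silylation may prevent clean formation of ketene acetal 15 in the one-pot sequence. The fallback separates reduction from enolisation and sets out from lactone 13. Copper hydride conjugate reduction ([(Ph3P)CuH]6 (cat.), Me(EtO)2SiH, t-BuOH, PhMe, rt) should give the saturated lactone F1 as a mixture of C3 epimers, which is of no consequence because C3 becomes trigonal again. Deprotonation with LiN(i-Pr)2 in THF at −78 °C and silylation with TMSCl/Et3N then form enolate 14 and ketene acetal 15 under non-reducing conditions. The fallback returns to the route at 15, and heating and hydrolysis as in step 9 lead on to acid 17.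

Step 6. A 1,3-boron shift in boronate 4 before addition (loss of the (E)-geometry and hence of the anti relation), or weak facial discrimination by the phosphoric acid on the α-branched enal 8, would erode diastereo- or enantioselectivity. The fallback sets out from 4 and 8 and replaces catalyst control by a resolution. The uncatalysed addition in toluene at rt goes through the same chair and should give the racemic borate ester F2 and, after aqueous work-up, the racemic anti alcohol F3. Sharpless kinetic resolution (Ti(Oi-Pr)4, D-(−)-diisopropyl tartrate, t-BuOOH (0.6 equiv), 4 Å MS, CH2Cl2, −20 °C) by the usual rule for secondary allylic alcohols epoxidises the (4R)-enantiomer faster. It should therefore convert the unwanted (4R,5S)-alcohol into the erythro epoxy alcohol F4 and leave 10, which is separated by chromatography and re-enters the route at step 7.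

Step 15. The CH2OH group sits on a ring carbon flanked by the quaternary centre and the trisubstituted alkene, so displacement of the oxyphosphonium ion by the phenoxide may be slow, and the activated alcohol may instead be consumed by alkylation of the hydrazide or by elimination. The fallback sets out from alcohol 23 and separates activation from substitution. Tf2O and 2,6-lutidine in CH2Cl2 at −78 °C should give the triflate F5, which is treated without storage with umbelliferone 24 and Cs2CO3 in DMF at 0 °C to rt (Williamson-type O-alkylation of the caesium phenoxide) to reach ether 25.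

Further compounds
F1 | step 9 | (3RS,5R,6S)-6-[(2E)-4-[(tert-butyldimethylsilyl)oxy]but-2-en-2-yl]-3-methyl-5-(prop-1-en-2-yl)oxan-2-one (saturated lactone, C3 epimers) | CC1C[C@H](C(C)=C)[C@@H](/C(C)=C/CO[Si](C)(C)C(C)(C)C)OC1=O
F2 | step 6 | racemic pinacol borate ester of the anti alcohol (1:1 mixture of 9 and its enantiomer) | C=C[C@H](C(C)=C)[C@H](OB1OC(C)(C)C(C)(C)O1)/C(C)=C/CO[Si](C)(C)C(C)(C)C.C=C[C@@H](C(C)=C)[C@@H](OB1OC(C)(C)C(C)(C)O1)/C(C)=C/CO[Si](C)(C)C(C)(C)C
F3 | step 6 | racemic anti-(2E)-1-[(tert-butyldimethylsilyl)oxy]-3-methyl-5-(prop-1-en-2-yl)hepta-2,6-dien-4-ol (1:1 mixture of 10 and its enantiomer) | C=C[C@H](C(C)=C)[C@H](O)/C(C)=C/CO[Si](C)(C)C(C)(C)C.C=C[C@@H](C(C)=C)[C@@H](O)/C(C)=C/CO[Si](C)(C)C(C)(C)C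
F4 | step 6 | erythro epoxy alcohol from the (4R,5S)-enantiomer: (1R,2S)-1-{3-[(tert-butyldimethylsilyloxy)methyl]-2-methyloxiran-2-yl}-2-(prop-1-en-2-yl)but-3-en-1-ol | C=C[C@@H](C(C)=C)[C@@H](O)[C@@]1(C)O[C@@H]1CO[Si](C)(C)C(C)(C)C
F5 | step 15 | methyl 3-[(1R,2R,5S)-1,3-dimethyl-5-(prop-1-en-2-yl)-2-{[(trifluoromethylsulfonyl)oxy]methyl}cyclohex-3-en-1-yl]propanoate (triflate) | C=C(C)[C@@H]1C=C(C)[C@H](COS(=O)(=O)C(F)(F)F)[C@](C)(CCC(=O)OC)C1
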